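The chain is numbered C1 (enoic acid carbon) to C14 (saturated carboxyl carbon). Everything rests on opening the oxirane retrosynthetically to a (3R,4Z)-allylic alcohol: C3, sp2 in the target, is carried as an expendable secondary carbinol, and the oxirane ring (O, C4, C5) holds C3 and C6 cis, so its alkene parent has C6 pressing on C3 by A(1,3) strain. Hydroxyl-directed peracid epoxidation then forms both C–O bonds, the three-membered ring and the C4/C5 stereocentres in one operation. The precursor is the C3–C14 methyl ester with the C12/C13 diol as silyl ethers, assembled by Negishi union of a (Z)-iodoalkene with an alkylzinc carrying an Evans syn-aldol dyad.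

Key step: step 13

Remark on the chemistry: the target is read as (2E,4S,5R,7S,12S,13R), with the C12 hydroxyl and the C13 hydroxymethyl syn along C11–C14, so an Evans syn-aldol with the (R)-auxiliary sets this dyad.

Step 1
Reactants: 1 (S)-3-bromo-2-methylpropan-1-ol; 2 trifluoromethanesulfonic anhydride
Product: 3 (S)-3-bromo-2-methylpropyl trifluoromethanesulfonate
Conditions: Tf2O, 2,6-lutidine, CH2Cl2, −78 °C; cold aqueous work-up, used at once
Reagents that add atoms: trifluoromethanesulfonic anhydride, O=S(=O)(OS(=O)(=O)C(F)(F)F)C(F)(F)F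
Why: Sulfonylation of the primary hydroxyl with Tf2O and a hindered pyridine base is a standard alcohol activation that does not touch the adjacent stereocentre (C7 of the target, taken from the chiral pool) or the bromide.

Step 2
Reactants: 3 (S)-3-bromo-2-methylpropyl trifluoromethanesulfonate; 4 5-bromopent-1-ene
Product: 6 (S)-8-bromo-7-methyloct-1-ene, via pent-4-en-1-ylmagnesium bromide 5 (not isolated)
Conditions: 4, Mg, THF, 25 °C; then 3, CuBr·SMe2 (5 mol%), THF, −78 → −20 °C
Reagents that add atoms: 5-bromopent-1-ene (as its Grignard reagent), C=CCCCBr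
Why: Copper-catalysed Kochi-type coupling of a Grignard reagent with a primary alkyl triflate forms the C8–C9 bond at the far more reactive sulfonate, while the equally β-branched bromide, kept as the latent C6 organometallic, should survive at low temperature.

Step 3
Reactants: 6 (S)-8-bromo-7-methyloct-1-ene; 7 ozone
Product: 9 (S)-7-bromo-6-methylheptanal, via ozonide 8 (not isolated)
Conditions: O3, CH2Cl2, −78 °C; then Me2S, −78 → 25 °C
Reagents that add atoms: ozone, [O-][O+]=O
Why: Ozonolysis with reductive work-up cleaves the only alkene to the C12 aldehyde, the primary bromide and the remote stereocentre being inert to ozone and dimethyl sulfide.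

Step 4
Reactants: 10 (R)-4-benzyloxazolidin-2-one; 11 (E)-but-2-enoyl chloride
Product: 13 (R)-4-benzyl-3-[(E)-but-2-enoyl]oxazolidin-2-one, via lithiated oxazolidinone 12 (not isolated)
Conditions: n-BuLi, THF, −78 °C; then 11, −78 → 0 °C
Reagents that add atoms: (E)-but-2-enoyl chloride, C/C=C/C(Cl)=O
Why: N-Acylation of the lithiated oxazolidinone with an acid chloride is the standard route to Evans imides and installs the crotonyl group that later supplies C13, C14 and a vinyl surrogate for the hydroxymethyl carbon.

Step 5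
Reactants: 13 (R)-4-benzyl-3-[(E)-but-2-enoyl]oxazolidin-2-one; 9 (S)-7-bromo-6-methylheptanal
Product: 16 (R)-4-benzyl-3-[(2R,3S,8S)-9-bromo-3-hydroxy-8-methyl-2-vinylnonanoyl]oxazolidin-2-one, via boron dienolate 14 (not isolated), via boron aldolate 15 (not isolated)
Conditions: Bu2BOTf, Et3N, CH2Cl2, −78 → 0 °C; then 9, −78 → 0 °C; then pH 7 buffer, MeOH, H2O2, 0 °C
Reagents that add atoms: none
Why: Evans syn-aldol reaction: soft enolisation gives the (Z)-boron dienolate, which adds through its α-carbon in a chair Zimmerman–Traxler transition state on the face opposite the benzyl group of the (R)-auxiliary, so C12 (S) and C13 (R) are set syn under auxiliary control while the vinyl group stays out of conjugation.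

Step 6
Reactants: 16 (R)-4-benzyl-3-[(2R,3S,8S)-9-bromo-3-hydroxy-8-methyl-2-vinylnonanoyl]oxazolidin-2-one; 17 methanol
Product: 18 methyl (2R,3S,8S)-9-bromo-3-hydroxy-8-methyl-2-vinylnonanoate
Conditions: MeMgBr, MeOH, CH2Cl2, 0 °C
Reagents that add atoms: methanol (as MeOMgBr), CO
Why: Chelation-assisted transesterification of the β-hydroxy imide with methoxymagnesium bromide releases the auxiliary at the exocyclic carbonyl under conditions mild enough that retro-aldol cleavage and migration of the β,γ-alkene should not compete.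

Step 7
Reactants: 18 methyl (2R,3S,8S)-9-bromo-3-hydroxy-8-methyl-2-vinylnonanoate; 7 ozone
Product: 20 methyl (2R,3S,8S)-9-bromo-3-hydroxy-2-(hydroxymethyl)-8-methylnonanoate, via ozonide 19 (not isolated)
Conditions: O3, CH2Cl2, −78 °C; then NaBH4, MeOH, −78 → 0 °C
Reagents that add atoms: ozone, [O-][O+]=O
Why: Ozonolysis followed at once by borohydride reduction of the ozonide converts the vinyl group into the C13 hydroxymethyl without letting the epimerisable 2-formyl ester build up, and at 0 °C borohydride should leave the methyl ester and the bromide alone.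

Step 8
Reactants: 20 methyl (2R,3S,8S)-9-bromo-3-hydroxy-2-(hydroxymethyl)-8-methylnonanoate; 21 tert-butyldimethylsilyl trifluoromethanesulfonate
Product: 22 methyl (2R,3S,8S)-9-bromo-3-[(tert-butyldimethylsilyl)oxy]-2-{[(tert-butyldimethylsilyl)oxy]methyl}-8-methylnonanoate
Conditions: TBSOTf, 2,6-lutidine, CH2Cl2, −78 → 0 °C
Reagents that add atoms: tert-butyldimethylsilyl trifluoromethanesulfonate, CC(C)(C)[Si](C)(C)OS(=O)(=O)C(F)(F)F
Why: Silylation of the primary and the secondary hydroxyl with a silyl triflate and a hindered base is fast at low temperature and gives fluoride-labile ethers that withstand organozinc, peracid, periodinane and phosphonate conditions.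

Step 9
Reactants: 23 (R)-but-3-yn-2-ol; 24 iodomethane
Product: 26 (R)-pent-3-yn-2-ol, via dilithio alkynolate 25 (not isolated)
Conditions: n-BuLi (2.1 equiv), THF, −78 → −20 °C; then MeI (1.05 equiv), DMPU, −78 → 0 °C
Reagents that add atoms: iodomethane, CI
Why: Alkylation of the acetylide carbon of the O,C-dianion with iodomethane is a standard alkyne homologation; the lithium alkoxide is much the poorer nucleophile and the carbinol stereocentre is not involved.

Step 10
Reactants: 26 (R)-pent-3-yn-2-ol; 27 iodine
Product: 29 (R,Z)-4-iodopent-3-en-2-ol, via cyclic vinylalanate 28 (not isolated)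
Conditions: NaAlH2(OCH2CH2OMe)2, THF, 0 → 25 °C; then EtOAc; then I2, THF, −78 → 0 °C
Reagents that add atoms: iodine, II
Why: Hydroxyl-directed trans-hydroalumination delivers hydride to the alkyne carbon next to the carbinol and places aluminium on the distal carbon within a five-membered alanate, and iodinolysis with retention gives iodine cis to the carbinol carbon, the (Z) geometry needed for C4=C5.

Step 11
Reactants: 29 (R,Z)-4-iodopent-3-en-2-ol; 30 chlorotrimethylsilane
Product: 31 (R,Z)-[(4-iodopent-3-en-2-yl)oxy]trimethylsilane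
Conditions: TMSCl, imidazole, CH2Cl2, 0 °C
Reagents that add atoms: chlorotrimethylsilane, C[Si](C)(C)Cl
Why: O-Silylation with chlorotrimethylsilane and imidazole masks the acidic hydroxyl so that it cannot protonate the alkylzinc in the coupling, as an ether that can later be removed without touching TBS groups.

Step 12
Reactants: 22 methyl (2R,3S,8S)-9-bromo-3-[(tert-butyldimethylsilyl)oxy]-2-{[(tert-butyldimethylsilyl)oxy]methyl}-8-methylnonanoate; 31 (R,Z)-[(4-iodopent-3-en-2-yl)oxy]trimethylsilane
Product: 34 methyl (2R,3S,8S,10Z,12R)-3-[(tert-butyldimethylsilyl)oxy]-2-{[(tert-butyldimethylsilyl)oxy]methyl}-12-hydroxy-8,10-dimethyltridec-10-enoate, via alkylzinc bromide 32 (not isolated), via coupled trimethylsilyl ether 33 (not isolated)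
Conditions: 22, Zn dust, I2 (5 mol%), DMA, 80 °C; then 31, PdCl2(dppf) (5 mol%), THF, 45 °C; then K2CO3, MeOH, 0 °C
Reagents that add atoms: none
Why: Zinc inserts into the primary C–Br bond in a polar amide solvent to give an ester-tolerant alkylzinc bromide, and palladium-catalysed Negishi sp3–sp2 coupling with the iodoalkene forms C5–C6 with retention of the (Z) geometry; brief basic methanolysis then frees only the trimethylsilyl-protected C3 hydroxyl.

Step 13
Reactants: 34 methyl (2R,3S,8S,10Z,12R)-3-[(tert-butyldimethylsilyl)oxy]-2-{[(tert-butyldimethylsilyl)oxy]methyl}-12-hydroxy-8,10-dimethyltridec-10-enoate; 35 3-chloroperoxybenzoic acid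
Product: 36 methyl (2R,3S,8S)-3-[(tert-butyldimethylsilyl)oxy]-2-{[(tert-butyldimethylsilyl)oxy]methyl}-9-{(2R,3S)-3-[(1R)-1-hydroxyethyl]-2-methyloxiran-2-yl}-8-methylnonanoate
Conditions: mCPBA, NaHCO3, CH2Cl2, −20 → 0 °C
Reagents that add atoms: 3-chloroperoxybenzoic acid, OOC(=O)c1cccc(Cl)c1
Why: The peracid hydrogen-bonds to the C3 hydroxyl and hands its terminal oxygen to C4=C5 in a single concerted, spiro (butterfly) transition state, so both C–O bonds form on one face and the (Z) geometry becomes the cis C3/C6 relation on the ring. The closest known reaction type is the threo-selective peracid epoxidation of (Z)-substituted secondary allylic alcohols. The oxirane (O, C4, C5) is made by atom transfer to the π-bond, a [2+1] addition; no exo or endo ring closure of a tethered nucleophile is involved. C4 (S) and C5 (R) are fixed together by the choice of π-face, which the (R)-C3 carbinol controls: A(1,3) strain with the cis C6 methylene makes the C3–H bond eclipse the alkene, the hydroxyl then lies over one face only, and oxygen is delivered to that face. The step needs π-facial selectivity, secured by the cis C6 substituent on the trisubstituted alkene, and chemoselectivity, secured because the electron-rich C4=C5 bond is the only oxidisable site once the other hydroxyls are silylated, with NaHCO3 protecting the acid-labile epoxy alcohol. The C3 stereocentre has then served its purpose and is erased in step 14.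

Step 14
Reactants: 36 methyl (2R,3S,8S)-3-[(tert-butyldimethylsilyl)oxy]-2-{[(tert-butyldimethylsilyl)oxy]methyl}-9-{(2R,3S)-3-[(1R)-1-hydroxyethyl]-2-methyloxiran-2-yl}-8-methylnonanoate
Product: 37 methyl (2R,3S,8S)-9-[(2R,3R)-3-acetyl-2-methyloxiran-2-yl]-3-[(tert-butyldimethylsilyl)oxy]-2-{[(tert-butyldimethylsilyl)oxy]methyl}-8-methylnonanoate
Conditions: Dess–Martin periodinane, NaHCO3, CH2Cl2, 0 → 25 °C
Reagents that add atoms: none
Why: Dess–Martin oxidation of the secondary carbinol under bicarbonate buffering gives the α,β-epoxy methyl ketone without acid that could open the oxirane and without base that could epimerise C4 (its descriptor changes to R only because the priorities change).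

Step 15
Reactants: 37 methyl (2R,3S,8S)-9-[(2R,3R)-3-acetyl-2-methyloxiran-2-yl]-3-[(tert-butyldimethylsilyl)oxy]-2-{[(tert-butyldimethylsilyl)oxy]methyl}-8-methylnonanoate; 38 trimethyl phosphonoacetate
Product: 40 dimethyl (2E,4S,5R,7S,12S,13R)-12-[(tert-butyldimethylsilyl)oxy]-13-{[(tert-butyldimethylsilyl)oxy]methyl}-4,5-epoxy-3,5,7-trimethyltetradec-2-enedioate, via sodium phosphonate carbanion 39 (not isolated)
Conditions: 38, NaH, THF, 0 °C; then 37, 0 → 25 °C
Reagents that add atoms: trimethyl phosphonoacetate, COC(=O)CP(=O)(OC)OC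
Why: Horner–Wadsworth–Emmons olefination of the methyl ketone forms C2=C3 with the ester trans to the larger oxiranyl substituent, so the (2E) isomer should predominate and any (2Z) isomer be separable; the stabilised carbanion is too weak a base to enolise the C14 ester.

Step 16
Reactants: 40 dimethyl (2E,4S,5R,7S,12S,13R)-12-[(tert-butyldimethylsilyl)oxy]-13-{[(tert-butyldimethylsilyl)oxy]methyl}-4,5-epoxy-3,5,7-trimethyltetradec-2-enedioate
Product: 41 dimethyl (2E,4S,5R,7S,12S,13R)-4,5-epoxy-12-hydroxy-13-(hydroxymethyl)-3,5,7-trimethyltetradec-2-enedioate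
Conditions: TBAF, AcOH (1:1), THF, 25 → 40 °C
Reagents that add atoms: none
Why: Fluoride-mediated Si–O cleavage, buffered with acetic acid so that the medium is neither basic enough for retro-aldol cleavage nor acidic enough to open the oxirane, should remove both TBS groups.

Step 17
Reactants: 41 dimethyl (2E,4S,5R,7S,12S,13R)-4,5-epoxy-12-hydroxy-13-(hydroxymethyl)-3,5,7-trimethyltetradec-2-enedioate; 42 lithium hydroxide
Product: 44 (2E,4S,5R,7S,12S,13R)-4,5-epoxy-12-hydroxy-13-(hydroxymethyl)-3,5,7-trimethyltetradec-2-enedioic acid, via dilithium dicarboxylate 43 (not isolated)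
Conditions: LiOH, THF/MeOH/H2O, 0 → 25 °C; then 0.5 M HCl to pH 4, 0 °C
Reagents that add atoms: lithium hydroxide, [Li+].[OH-]
Why: Saponification of both methyl esters with hydroxide, the β-hydroxy ester first and the β,β-disubstituted enoate more slowly, should spare the base-stable oxirane, and careful acidification to pH 4 at 0 °C liberates the diacid.

Compound list
1 | (S)-3-bromo-2-methylpropan-1-ol | BrC[C@@H](C)CO | starting material
2 | trifluoromethanesulfonic anhydride | O=S(=O)(OS(=O)(=O)C(F)(F)F)C(F)(F)F | starting material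
3 | (S)-3-bromo-2-methylpropyl trifluoromethanesulfonate | BrC[C@@H](C)COS(=O)(=O)C(F)(F)F | intermediate
4 | 5-bromopent-1-ene | C=CCCCBr | starting material
5 | pent-4-en-1-ylmagnesium bromide | C=CCCC[Mg]Br | intermediate
6 | (S)-8-bromo-7-methyloct-1-ene | BrC[C@@H](C)CCCCC=C | intermediate
7 | ozone | [O-][O+]=O | starting material
8 | 3-[(5S)-6-bromo-5-methylhexyl]-1,2,4-trioxolane (ozonide of 6, both epimers at the ring carbon) | BrC[C@@H](C)CCCCC1OCOO1 | intermediate
9 | (S)-7-bromo-6-methylheptanal | BrC[C@@H](C)CCCCC=O | intermediate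
10 | (R)-4-benzyloxazolidin-2-one | O=C1N[C@H](Cc2ccccc2)CO1 | starting material
11 | (E)-but-2-enoyl chloride | C/C=C/C(Cl)=O | starting material
12 | lithium (R)-4-benzyl-2-oxooxazolidin-3-ide | [Li]N1[C@H](Cc2ccccc2)COC1=O | intermediate
13 | (R)-4-benzyl-3-[(E)-but-2-enoyl]oxazolidin-2-one | C/C=C/C(=O)N1[C@H](Cc2ccccc2)COC1=O | intermediate
14 | (Z)-dibutylboron dienolate of 13 (O-boryl group cis to the vinyl group) | C=C/C=C(\OB(CCCC)CCCC)N1[C@H](Cc2ccccc2)COC1=O | intermediate
15 | O-dibutylboryl aldolate of 16 | BrC[C@@H](C)CCCC[C@H](OB(CCCC)CCCC)[C@@H](C=C)C(=O)N1[C@H](Cc2ccccc2)COC1=O | intermediate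
16 | (R)-4-benzyl-3-[(2R,3S,8S)-9-bromo-3-hydroxy-8-methyl-2-vinylnonanoyl]oxazolidin-2-one | BrC[C@@H](C)CCCC[C@H](O)[C@@H](C=C)C(=O)N1[C@H](Cc2ccccc2)COC1=O | intermediate
17 | methanol | CO | starting material
18 | methyl (2R,3S,8S)-9-bromo-3-hydroxy-8-methyl-2-vinylnonanoate | BrC[C@@H](C)CCCC[C@H](O)[C@@H](C=C)C(=O)OC | intermediate
19 | ozonide of 18 (1,2,4-trioxolan-3-yl in place of vinyl, both epimers at the ring carbon) | BrC[C@@H](C)CCCC[C@H](O)[C@@H](C1OCOO1)C(=O)OC | intermediate
20 | methyl (2R,3S,8S)-9-bromo-3-hydroxy-2-(hydroxymethyl)-8-methylnonanoate | BrC[C@@H](C)CCCC[C@H](O)[C@@H](CO)C(=O)OC | intermediate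
21 | tert-butyldimethylsilyl trifluoromethanesulfonate | CC(C)(C)[Si](C)(C)OS(=O)(=O)C(F)(F)F | starting material
22 | methyl (2R,3S,8S)-9-bromo-3-[(tert-butyldimethylsilyl)oxy]-2-{[(tert-butyldimethylsilyl)oxy]methyl}-8-methylnonanoate | BrC[C@@H](C)CCCC[C@H](O[Si](C)(C)C(C)(C)C)[C@@H](CO[Si](C)(C)C(C)(C)C)C(=O)OC | intermediate
23 | (R)-but-3-yn-2-ol | C[C@@H](O)C#C | starting material
24 | iodomethane | CI | starting material
25 | dilithium salt of 23 (lithium alkoxide, lithium acetylide) | C[C@@H](O[Li])C#C[Li] | intermediate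
26 | (R)-pent-3-yn-2-ol | C[C@@H](O)C#CC | intermediate
27 | iodine | II | starting material
28 | sodium salt of the five-membered cyclic vinylalanate from 26 (ring O–Al–C(CH3)=CH–CH(CH3), two 2-methoxyethoxy groups on Al, R at the carbinol carbon) | C[C@H]1O[Al-](OCCOC)(OCCOC)C(C)=C1.[Na+] | intermediate
29 | (R,Z)-4-iodopent-3-en-2-ol | C[C@@H](O)/C=C(/C)I | intermediate
30 | chlorotrimethylsilane | C[Si](C)(C)Cl | starting material
31 | (R,Z)-[(4-iodopent-3-en-2-yl)oxy]trimethylsilane | C[C@@H](O[Si](C)(C)C)/C=C(/C)I | intermediate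
32 | alkylzinc bromide from 22 (ZnBr in place of Br at C9) | Br[Zn]C[C@@H](C)CCCC[C@H](O[Si](C)(C)C(C)(C)C)[C@@H](CO[Si](C)(C)C(C)(C)C)C(=O)OC | intermediate
33 | methyl (2R,3S,8S,10Z,12R)-3-[(tert-butyldimethylsilyl)oxy]-2-{[(tert-butyldimethylsilyl)oxy]methyl}-8,10-dimethyl-12-[(trimethylsilyl)oxy]tridec-10-enoate | C[C@@H](O[Si](C)(C)C)/C=C(/C)C[C@@H](C)CCCC[C@H](O[Si](C)(C)C(C)(C)C)[C@@H](CO[Si](C)(C)C(C)(C)C)C(=O)OC | intermediate
34 | methyl (2R,3S,8S,10Z,12R)-3-[(tert-butyldimethylsilyl)oxy]-2-{[(tert-butyldimethylsilyl)oxy]methyl}-12-hydroxy-8,10-dimethyltridec-10-enoate | C[C@@H](O)/C=C(/C)C[C@@H](C)CCCC[C@H](O[Si](C)(C)C(C)(C)C)[C@@H](CO[Si](C)(C)C(C)(C)C)C(=O)OC | intermediate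
35 | 3-chloroperoxybenzoic acid | OOC(=O)c1cccc(Cl)c1 | starting material
36 | methyl (2R,3S,8S)-3-[(tert-butyldimethylsilyl)oxy]-2-{[(tert-butyldimethylsilyl)oxy]methyl}-9-{(2R,3S)-3-[(1R)-1-hydroxyethyl]-2-methyloxiran-2-yl}-8-methylnonanoate | C[C@@H](O)[C@@H]1O[C@]1(C)C[C@@H](C)CCCC[C@H](O[Si](C)(C)C(C)(C)C)[C@@H](CO[Si](C)(C)C(C)(C)C)C(=O)OC | intermediate
37 | methyl (2R,3S,8S)-9-[(2R,3R)-3-acetyl-2-methyloxiran-2-yl]-3-[(tert-butyldimethylsilyl)oxy]-2-{[(tert-butyldimethylsilyl)oxy]methyl}-8-methylnonanoate | CC(=O)[C@@H]1O[C@]1(C)C[C@@H](C)CCCC[C@H](O[Si](C)(C)C(C)(C)C)[C@@H](CO[Si](C)(C)C(C)(C)C)C(=O)OC | intermediate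
38 | trimethyl phosphonoacetate | COC(=O)CP(=O)(OC)OC | starting material
39 | sodium salt of the carbanion of 38 | COC(=O)[CH-]P(=O)(OC)OC.[Na+] | intermediate
40 | dimethyl (2E,4S,5R,7S,12S,13R)-12-[(tert-butyldimethylsilyl)oxy]-13-{[(tert-butyldimethylsilyl)oxy]methyl}-4,5-epoxy-3,5,7-trimethyltetradec-2-enedioate | C/C(=C\C(=O)OC)[C@@H]1O[C@]1(C)C[C@@H](C)CCCC[C@H](O[Si](C)(C)C(C)(C)C)[C@@H](CO[Si](C)(C)C(C)(C)C)C(=O)OC | intermediate
41 | dimethyl (2E,4S,5R,7S,12S,13R)-4,5-epoxy-12-hydroxy-13-(hydroxymethyl)-3,5,7-trimethyltetradec-2-enedioate | C/C(=C\C(=O)OC)[C@@H]1O[C@]1(C)C[C@@H](C)CCCC[C@H](O)[C@@H](CO)C(=O)OC | intermediate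
42 | lithium hydroxide | [Li+].[OH-] | starting material
43 | dilithium salt of 44 | C/C(=C\C(=O)[O-])[C@@H]1O[C@]1(C)C[C@@H](C)CCCC[C@H](O)[C@@H](CO)C(=O)[O-].[Li+].[Li+] | intermediate
44 | (2E,4S,5R,7S,12S,13R)-4,5-epoxy-12-hydroxy-13-(hydroxymethyl)-3,5,7-trimethyltetradec-2-enedioic acid (CNP0468463.2) | C/C(=C\C(=O)O)[C@@H]1O[C@]1(C)C[C@@H](C)CCCC[C@H](O)[C@@H](CO)C(=O)O | target

Total step count: 17.
Longest linear sequence: 13 steps (1, 2, 3, 5, 6, 7, 8, 12, 13, 14, 15, 16, 17).

Steps most likely to fail

Step 13. The risk is poor π-facial discrimination if the A(1,3)-locked rotamer does not dominate, or acid-promoted opening or rearrangement of the epoxy alcohol by the carboxylic acid by-product. The fallback sets out again from 34 and replaces substrate direction by catalyst control. It is a Shi epoxidation with the L-fructose-derived enantiomer of the Shi ketone (KHSO5 as 2KHSO5·KHSO4·K2SO4, K2CO3, MeCN/dimethoxymethane/aqueous buffer, 0 °C). The D-fructose ketone is expected, by its spiro dioxirane transition state, to attack the other face of this trisubstituted alkene, so the enantiomeric ketone should give the (4S,5R) oxirane in the same sense as the substrate bias. The product is 36 itself, where the route is rejoined; no new compound arises (F0).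

Step 12. The risk is sluggish zinc insertion into the β-branched bromide, protonolysis of the organozinc, or slow transmetalation that lets β-hydride elimination and alkene isomerisation compete. The fallback sets out from 22 and 31 and joins them by nickel-catalysed reductive cross-electrophile coupling, with no preformed organometallic (NiBr2(dme), 4,4′-di-tert-butyl-2,2′-bipyridine, Mn powder, NaI, DMA, 40 °C). This should give 33, which is methanolysed as before, and the route is rejoined at 34; no new compound arises (F0).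

Step 6. The risk is base-induced migration of the β,γ-alkene into conjugation, which would destroy C13, or retro-aldol cleavage during transesterification. The fallback sets out from 16 and splits the operation into hydrolysis and neutral O-methylation. LiOH/H2O2 (THF/H2O, 0 °C, Na2SO3 quench) cleaves the exocyclic imide carbonyl through the weakly basic hydroperoxide to give (2R,3S,8S)-9-bromo-3-hydroxy-8-methyl-2-vinylnonanoic acid F1. Methylation of F1 with TMSCHN2 (MeOH/toluene, 0 °C) rejoins the route at 18.

Further compounds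
F0 | step 13 | none | none
F0 | step 12 | none | none
F1 | step 6 | (2R,3S,8S)-9-bromo-3-hydroxy-8-methyl-2-vinylnonanoic acid | BrC[C@@H](C)CCCC[C@H](O)[C@@H](C=C)C(=O)O
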